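**Assumptions**

- The target (C21H20O5) has no stereocentre and no stereogenic double bond (the prenyl alkene ends in two methyl groups). It is therefore one achiral compound, no enantiocontrol is needed, and the racemic C2 centre of the starting flavanone is erased in the key step.
- A total synthesis is taken to mean that the 3-arylchromone nucleus is made in the route and is not bought as a ready-made isoflavone.

**Numbering used throughout**

1 (±)-naringenin; 2 7-O-methyl ether of 1; 3 4′-O-benzyl ether of 2; 4 5-O-acetate of 3; 5 acetylated isoflavone (not isolated); 6 benzyl-protected 5-hydroxy-7-methoxyisoflavone; 7 6-iodide of 6; 8 debenzylated 6-iodide; 9 prenylboronic acid pinacol ester; 10 Gancaonin G.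

## Analysis of the target

Gancaonin G is an isoflavone: a 4H-chromen-4-one in which benzene ring A (C4a–C8a) is fused to the γ-pyranone ring C (O1, C2, C3, C4). The 4-hydroxyphenyl ring B sits on C3 through the C3–C1′ bond, and C2 is an unsubstituted CH next to O1. Ring A is fully differentiated: C5 carries an OH hydrogen-bonded to the C4 carbonyl, C6 a 3-methylbut-2-enyl (prenyl) group, C7 a methoxy group and C8 a hydrogen. There is no stereocentre and no E/Z element, so the whole difficulty is constitutional. The sensitive groups are the prenyl alkene beside the free 5-OH and the electrophilic C2 of the pyranone. Acid closes the prenyl group onto O5 to a 2,2-dimethylchroman, electrophiles and oxidants (I+, Tl(III), I(III)) add to it, and hydrogenation reduces it; hydroxide can open the vinylogous ester at C2. The hard points are therefore (a) ring B on C3 rather than C2, (b) C6 against C8, two ring-A positions each flanked by two oxygens and differing only in their neighbour (5-OH against O1), (c) one methyl on O7 among three phenolic oxygens, and (d) a prenyl group that must arrive late, after which no acid, hydrogen or strong Lewis acid may be used. The feature that invites a bold move is the C3–C1′ bond together with the C2–H. An isoflavone is a flavanone whose ring B has shifted from C2 to C3, which is how the biosynthesis makes it, and the flavanone with exactly this 5,7,4′-oxygenation is the commodity naringenin 1.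

## Retrosynthetic reasoning

**C6–C1″ bond (10 ⇒ 8 + 9).** The prenyl group is cut off last, because it survives neither the oxidant of the key step nor any removal of an O4′ protecting group. Cutting at the aryl–allyl bond leaves an aryl iodide 8 and the commercial C5 boronate 9. The forward reaction has to join a doubly ortho-substituted, phenol-bearing aryl iodide to the primary terminus of the allyl unit under conditions free of acid and oxidant.

**O4′–benzyl and C6–I bonds (8 ⇒ 7 ⇒ 6).** The iodine in 7 is placed by the free 5-OH of 6, which has only one open ortho position, C6. This is the relay that distinguishes C6 from C8. Ring B must be capped during iodination (a free 4′-phenol would be iodinated at C3′) and must be uncapped before the prenyl group is present, hence the benzyl ether is removed between the two events (7 ⇒ 8).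

**C3–C1′ bond formed, C2–C1′ bond broken (6 ⇒ 5 ⇒ 4).** This is the key disconnection. The isoflavone 5 is traced back to the isomeric flavanone 4 by a 1,2-shift of ring B from C2 to C3 with oxidation, the laboratory copy of the biosynthetic step. It is cut here because this single bond exchange converts a cheap, one-piece C15 skeleton into the target skeleton and creates the C2=C3 unsaturation in the same operation. No two-fragment assembly of ring C is then needed. The forward reaction has to functionalise C3 electrophilically, let the electron-rich ring B migrate rather than lose the C2 proton, and leave ring A alone. The acetate in 5 is removed in the same flask to give 6.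

**Protecting-group pattern (4 ⇒ 3 ⇒ 2 ⇒ 1).** The three phenols of 1 differ enough in acidity and hydrogen bonding to be addressed one by one without detours. O7 (most acidic) takes the methyl group that stays in the target. O4′ takes a benzyl group, which keeps ring B electron-rich for the shift. The chelated O5 takes an acetate, which frees the C4 ketone for enolisation and shields ring A from the oxidant.

## Alternatives that were turned down

**Alternative 1:** The textbook disconnection cuts the C3–C1′ bond as a Suzuki–Miyaura coupling. In the forward sense, acetophenone A1 is converted to an enaminone and cyclised with an iodine electrophile to the 3-iodochromone A2, which is coupled with boronic acid A3 to give prunetin A4; protection and prenylation then follow as in the present route. It was turned down for these reasons: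
- It spends three bond-forming operations (C2 insertion, O1–C2 closure, C3–C1′ coupling) to assemble a C15 skeleton that exists in one piece as its flavanone isomer.
- The free, acidic hydroxyls of A1 interfere with formamide-acetal chemistry and would cost protection steps.
- The iodocyclisation excludes an early prenyl group, since iodoetherification with the flanking phenol would compete. A prenylated A1 would also have two non-equivalent hydroxyls that close to 6- and 8-prenyl chromones.
- It is therefore no shorter, solves none of the ring-A problem, and is the route most chemists would draw first.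

**Alternative 2:** The classical deoxybenzoin disconnection cuts C4–C4a and both bonds to C2. In the forward sense, phenol A5 is acylated with arylacetic acid A6 under a boron Lewis acid to deoxybenzoin A7, and a Vilsmeier-type one-carbon reagent closes ring C in the same pot to A4. It was turned down for these reasons:
- A5 has two kinds of open position. Acylation between the hydroxyls gives A7, but acylation between OH and OMe leads to the 7-hydroxy-5-methoxy series.
- The hot Lewis acid would cyclise a prenyl group onto the neighbouring phenol, so the prenyl group cannot come in with the phenol.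
- It ends at unprotected A4 and needs the same endgame plus a protection step, and it uses the Lewis acid in solvent quantity.

**Alternative 3:** A sigmatropic disconnection of the C6–C1″ bond. The tertiary allyl ether A8 (the 5-O-(2-methylbut-3-en-2-yl) ether of 6) would undergo an aromatic Claisen rearrangement, which can only reach C6 because C4a is blocked, and would give the benzyl-protected target A9. It was turned down for these reasons:
- Making a tertiary ether at the hydrogen-bonded, peri-hindered O5 is the hard step; it takes two operations through the propargyl ether and is poorly suited to chelated phenols.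
- Tertiary allyl aryl ethers tend to ionise and lose the C5 unit on heating.
- A9 still carries the benzyl group, and its removal by hydrogen or a boron halide is not compatible with the prenyl group.
- It decorates the skeleton and builds none of it.

Key step: step 4

## Route

Step 1
Reactants: 1 (±)-naringenin
Product: 2 (±)-5-hydroxy-2-(4-hydroxyphenyl)-7-methoxychroman-4-one (sakuranetin)
Conditions: MeI (1.05 equiv), K2CO3 (1.0 equiv), DMF, 0 °C to rt
Reagents that add atoms: iodomethane, CI
Why: Williamson etherification under acidity control: the 7-OH (para to the C4 carbonyl, a vinylogous acid) is the most acidic phenol, the 5-OH is locked in a hydrogen bond to C4=O and the 4′-OH is about two pKa units weaker, so one equivalent of base and methyl iodide should alkylate O7 first.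

Step 2
Reactants: 2 (±)-sakuranetin
Product: 3 (±)-2-[4-(benzyloxy)phenyl]-5-hydroxy-7-methoxychroman-4-one
Conditions: BnBr (1.1 equiv), K2CO3 (1.2 equiv), DMF, rt
Reagents that add atoms: benzyl bromide, BrCc1ccccc1
Why: Williamson etherification of the only remaining unchelated phenol; the benzyl ether keeps ring B electron-rich for the later aryl shift and can be removed without hydrogen before the prenyl group arrives.

Step 3
Reactants: 3 (±)-2-[4-(benzyloxy)phenyl]-5-hydroxy-7-methoxychroman-4-one
Product: 4 (±)-2-[4-(benzyloxy)phenyl]-7-methoxy-4-oxochroman-5-yl acetate
Conditions: Ac2O (3 equiv), pyridine, DMAP (cat.), rt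
Reagents that add atoms: acetic anhydride, CC(=O)OC(C)=O
Why: DMAP-catalysed acylation of the hydrogen-bonded 5-OH, as in the peracetylation of flavanones; the acetate breaks the chelate so that the C4 ketone enolises normally and keeps ring A from reacting as a phenol with iodine(III).

Step 4
Reactants: 4 (±)-2-[4-(benzyloxy)phenyl]-7-methoxy-4-oxochroman-5-yl acetate
Product: 6 3-[4-(benzyloxy)phenyl]-5-hydroxy-7-methoxy-4H-chromen-4-one, via acetylated isoflavone 5 (not isolated)
Conditions: PhI(OH)OTs (1.2 equiv), MeCN, 70 °C; then aq. Na2S2O3 (destroys excess oxidant), K2CO3, MeOH, rt, same flask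
Reagents that add atoms: none
Why: [Hydroxy(tosyloxy)iodo]benzene, an electrophilic iodine(III) reagent, attacks the acid-formed enol of the C4 ketone at C3 on the face anti to the C2 aryl group and gives a trans C3–I(III) species. In its diaxial conformer the 4-benzyloxyphenyl ring is antiperiplanar to the C3–I bond and shifts from C2 to C3 through a phenonium ion as iodobenzene leaves, the O1 lone pair stabilises the C2 cation as an oxocarbenium ion, and loss of the C3 proton gives the chromone 5. The closest known reaction type is the iodine(III)- or thallium(III)-mediated oxidative 2,3-aryl migration of flavanones to isoflavones, the laboratory counterpart of the isoflavone synthase step. No ring is closed (ring C is kept and re-wired: C2–C1′ breaks, C3–C1′ forms, C2=C3 appears) and no stereocentre is made; the racemic C2 centre of 4 is erased. The step needs the aryl shift to beat loss of the C2 proton (which would give the 2-aryl chromone), capture of the C3 iodane by tosylate, and contraction of ring C by migration of ring A. The p-alkoxy group raises the migratory aptitude of ring B, the absence of methanol or orthoester during the oxidation keeps C4 a ketone so that ring-A migration would require an acylium ion, and the 5-acetate frees the ketone from the chelate and deactivates ring A. Carbonate in methanol then removes the acetate from 5 by transesterification and should give 6.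

Step 5
Reactants: 6 3-[4-(benzyloxy)phenyl]-5-hydroxy-7-methoxy-4H-chromen-4-one
Product: 7 3-[4-(benzyloxy)phenyl]-5-hydroxy-6-iodo-7-methoxy-4H-chromen-4-one
Conditions: BnMe3N+ ICl2− (1.05 equiv), CaCO3, CH2Cl2–MeOH, rt
Reagents that add atoms: benzyltrimethylammonium dichloroiodate, C[N+](C)(C)Cc1ccccc1.Cl[I-]Cl
Why: Electrophilic aromatic iodination of a phenol with a dichloroiodate salt, buffered by CaCO3; the free, chelated 5-OH activates its only open ortho position C6, the preference known for 5-hydroxy-7-alkoxychromones, while the benzyl-capped ring B is a much weaker nucleophile.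

Step 6
Reactants: 7 3-[4-(benzyloxy)phenyl]-5-hydroxy-6-iodo-7-methoxy-4H-chromen-4-one
Product: 8 5-hydroxy-3-(4-hydroxyphenyl)-6-iodo-7-methoxy-4H-chromen-4-one
Conditions: BCl3 (3 equiv), pentamethylbenzene (3 equiv), CH2Cl2, −78 °C; MeOH quench, aqueous work-up
Reagents that add atoms: none
Why: Lewis-acid debenzylation with a non-basic cation scavenger: BCl3 ionises the aryl benzyl ether at low temperature and pentamethylbenzene traps the benzyl cation by Friedel–Crafts alkylation, so the aryl iodide, the 7-OMe group (no neighbouring carbonyl to assist its cleavage) and the chromone should survive. Placing it here means no deprotection is needed once the prenyl group is in.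

Step 7
Reactants: 8 5-hydroxy-3-(4-hydroxyphenyl)-6-iodo-7-methoxy-4H-chromen-4-one, 9 prenylboronic acid pinacol ester
Product: 10 Gancaonin G
Conditions: 9 (2 equiv), Pd(OAc)2 (5 mol %), SPhos (10 mol %), K3PO4 (3 equiv), THF–H2O, 60 °C, degassed
Reagents that add atoms: none
Why: Suzuki–Miyaura coupling of an aryl iodide with an allylic boronate: after oxidative addition and transmetalation the allylpalladium species equilibrates through its η3 form, and reductive elimination at the unsubstituted terminus is expected because bond formation at the tertiary terminus next to a 2,6-dioxygenated aryl carbon is sterically prohibitive. Aqueous phosphate tolerates the free phenols, and the new alkene never meets acid or oxidant.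

## Compound list

1 | (±)-naringenin, 5,7-dihydroxy-2-(4-hydroxyphenyl)chroman-4-one (racemate, C2 unspecified) | O=C1CC(c2ccc(O)cc2)Oc2cc(O)cc(O)c12 | starting material
2 | (±)-sakuranetin, 5-hydroxy-2-(4-hydroxyphenyl)-7-methoxychroman-4-one (racemate) | COc1cc(O)c2c(c1)OC(c1ccc(O)cc1)CC2=O | intermediate
3 | (±)-2-[4-(benzyloxy)phenyl]-5-hydroxy-7-methoxychroman-4-one (racemate) | COc1cc(O)c2c(c1)OC(c1ccc(OCc3ccccc3)cc1)CC2=O | intermediate
4 | (±)-2-[4-(benzyloxy)phenyl]-7-methoxy-4-oxochroman-5-yl acetate (racemate) | COc1cc(OC(C)=O)c2c(c1)OC(c1ccc(OCc3ccccc3)cc1)CC2=O | intermediate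
5 | 3-[4-(benzyloxy)phenyl]-7-methoxy-4-oxo-4H-chromen-5-yl acetate | COc1cc2occ(-c3ccc(OCc4ccccc4)cc3)c(=O)c2c(OC(C)=O)c1 | intermediate
6 | 3-[4-(benzyloxy)phenyl]-5-hydroxy-7-methoxy-4H-chromen-4-one | COc1cc2occ(-c3ccc(OCc4ccccc4)cc3)c(=O)c2c(O)c1 | intermediate
7 | 3-[4-(benzyloxy)phenyl]-5-hydroxy-6-iodo-7-methoxy-4H-chromen-4-one | COc1cc2occ(-c3ccc(OCc4ccccc4)cc3)c(=O)c2c(O)c1I | intermediate
8 | 5-hydroxy-3-(4-hydroxyphenyl)-6-iodo-7-methoxy-4H-chromen-4-one | COc1cc2occ(-c3ccc(O)cc3)c(=O)c2c(O)c1I | intermediate
9 | 4,4,5,5-tetramethyl-2-(3-methylbut-2-en-1-yl)-1,3,2-dioxaborolane (prenylboronic acid pinacol ester) | CC(C)=CCB1OC(C)(C)C(C)(C)O1 | starting material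
10 | Gancaonin G, 5-hydroxy-3-(4-hydroxyphenyl)-7-methoxy-6-(3-methylbut-2-en-1-yl)-4H-chromen-4-one | COc1cc2occ(-c3ccc(O)cc3)c(=O)c2c(O)c1CC=C(C)C | target

## Step count and risk

Total step count: 7 steps. Longest linear sequence: 7 steps (1 to 10); 9 is purchased.

Steps least certain to work:

**Step 4 (key step).** The C3 iodane may collapse by loss of the C2 proton (dehydrogenation to the 2-aryl chromone) or by tosylate capture instead of the aryl shift, because the shift needs the trans-diaxial conformer. Iodine(III) may also attack the electron-rich ring A. The fallback is the open-chain version of the same rearrangement, in which no such elimination competes. It sets out from 3 and comes back at 6. Excess NaH and chloromethyl methyl ether in DMF should open the pyranone by E1cB and cap both phenoxides to give the chalcone (E)-3-[4-(benzyloxy)phenyl]-1-[4-methoxy-2,6-bis(methoxymethoxy)phenyl]prop-2-en-1-one F1. Thallium(III) nitrate in methanol–trimethyl orthoformate should then induce the 1,2-aryl shift to the acetal 2-[4-(benzyloxy)phenyl]-3,3-dimethoxy-1-[4-methoxy-2,6-bis(methoxymethoxy)phenyl]propan-1-one F2. Warm methanolic HCl removes both methoxymethyl groups and closes ring C; because ring A of F2 is symmetric, closure onto either hydroxyl gives 6.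

**Step 7.** Reductive loss of iodine may compete (β-hydride elimination from the prenyl–palladium intermediate gives a palladium hydride), as may coupling at the tertiary allyl terminus. The phenoxides also make oxidative addition at the hindered C6 slow. The fallback builds the prenyl group in two C–C events. It sets out from 8 and comes back at 10. Suzuki–Miyaura coupling of 8 with allylboronic acid pinacol ester, whose allyl unit has two identical termini and no β-hydrogen problem, should give 5-hydroxy-3-(4-hydroxyphenyl)-7-methoxy-6-(prop-2-en-1-yl)-4H-chromen-4-one F3. Olefin cross-metathesis of F3 with excess 2-methyl-2-butene (second-generation Ru benzylidene catalyst, CH2Cl2, 40 °C) should then give 10.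

**Step 5.** Iodination may go to C8 (para to the 5-OH) or twice, since C6 and C8 are electronically close. The fallback replaces electrophilic substitution by a sigmatropic relay from O5 that can only reach C6. It sets out from 6 and comes back at 10, bypassing 7 and 8. Allyl bromide and K2CO3 in DMF at 60 °C should give 3-[4-(benzyloxy)phenyl]-7-methoxy-5-(prop-2-en-1-yloxy)-4H-chromen-4-one F4. An aromatic Claisen rearrangement (N,N-diethylaniline, about 200 °C) should deliver 3-[4-(benzyloxy)phenyl]-5-hydroxy-7-methoxy-6-(prop-2-en-1-yl)-4H-chromen-4-one F5, because C4a, the other ortho position, is blocked. BCl3 with pentamethylbenzene at −78 °C removes the benzyl group to give F3, and the cross-metathesis described for step 7 gives 10.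

**Step 1.** Over-alkylation at O4′ alongside incomplete conversion may give a mixture of mono- and dimethyl ethers that is laborious to separate. The fallback uses a protecting-group relay instead of acidity control. It sets out from 1 and comes back at 2. Peracetylation (Ac2O, pyridine) gives (±)-naringenin triacetate F6. Thiophenol and imidazole in N-methylpyrrolidone should remove only the 7-O-acetyl group, the most activated aryl ester, to give (±)-4-(5-acetoxy-7-hydroxy-4-oxochroman-2-yl)phenyl acetate F7. Mitsunobu methylation (MeOH, PPh3, DIAD) gives (±)-4-(5-acetoxy-7-methoxy-4-oxochroman-2-yl)phenyl acetate F8, and K2CO3 in methanol gives 2.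

## Further compounds

F1 | step 4 | (E)-3-[4-(benzyloxy)phenyl]-1-[4-methoxy-2,6-bis(methoxymethoxy)phenyl]prop-2-en-1-one | COCOc1cc(OC)cc(OCOC)c1C(=O)/C=C/c1ccc(OCc2ccccc2)cc1
F2 | step 4 | 2-[4-(benzyloxy)phenyl]-3,3-dimethoxy-1-[4-methoxy-2,6-bis(methoxymethoxy)phenyl]propan-1-one | COCOc1cc(OC)cc(OCOC)c1C(=O)C(c1ccc(OCc2ccccc2)cc1)C(OC)OC
F3 | step 7 | 5-hydroxy-3-(4-hydroxyphenyl)-7-methoxy-6-(prop-2-en-1-yl)-4H-chromen-4-one | C=CCc1c(OC)cc2occ(-c3ccc(O)cc3)c(=O)c2c1O
F4 | step 5 | 3-[4-(benzyloxy)phenyl]-7-methoxy-5-(prop-2-en-1-yloxy)-4H-chromen-4-one | C=CCOc1cc(OC)cc2occ(-c3ccc(OCc4ccccc4)cc3)c(=O)c12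
F5 | step 5 | 3-[4-(benzyloxy)phenyl]-5-hydroxy-7-methoxy-6-(prop-2-en-1-yl)-4H-chromen-4-one | C=CCc1c(OC)cc2occ(-c3ccc(OCc4ccccc4)cc3)c(=O)c2c1O
F6 | step 1 | (±)-naringenin triacetate, 2-(4-acetoxyphenyl)-4-oxochroman-5,7-diyl diacetate (racemate) | CC(=O)Oc1ccc(C2CC(=O)c3c(OC(C)=O)cc(OC(C)=O)cc3O2)cc1
F7 | step 1 | (±)-4-(5-acetoxy-7-hydroxy-4-oxochroman-2-yl)phenyl acetate (racemate) | CC(=O)Oc1ccc(C2CC(=O)c3c(OC(C)=O)cc(O)cc3O2)cc1
F8 | step 1 | (±)-4-(5-acetoxy-7-methoxy-4-oxochroman-2-yl)phenyl acetate (racemate) | COc1cc(OC(C)=O)c2c(c1)OC(c1ccc(OC(C)=O)cc1)CC2=O
A1 | alternative 1 | 1-(2,6-dihydroxy-4-methoxyphenyl)ethan-1-one | CC(=O)c1c(O)cc(OC)cc1O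
A2 | alternative 1 | 5-hydroxy-3-iodo-7-methoxy-4H-chromen-4-one | COc1cc(O)c2c(c1)occ(I)c2=O
A3 | alternative 1 | (4-hydroxyphenyl)boronic acid | OB(O)c1ccc(O)cc1
A4 | alternative 1 | prunetin, 5-hydroxy-3-(4-hydroxyphenyl)-7-methoxy-4H-chromen-4-one | COc1cc(O)c2c(c1)occ(-c1ccc(O)cc1)c2=O
A5 | alternative 2 | 5-methoxybenzene-1,3-diol | COc1cc(O)cc(O)c1
A6 | alternative 2 | 2-(4-hydroxyphenyl)acetic acid | OC(=O)Cc1ccc(O)cc1
A7 | alternative 2 | 1-(2,6-dihydroxy-4-methoxyphenyl)-2-(4-hydroxyphenyl)ethan-1-one | COc1cc(O)c(C(=O)Cc2ccc(O)cc2)c(O)c1
A8 | alternative 3 | 3-[4-(benzyloxy)phenyl]-7-methoxy-5-[(2-methylbut-3-en-2-yl)oxy]-4H-chromen-4-one | COc1cc(OC(C)(C)C=C)c2c(c1)occ(-c1ccc(OCc3ccccc3)cc1)c2=O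
A9 | alternative 3 | 3-[4-(benzyloxy)phenyl]-5-hydroxy-7-methoxy-6-(3-methylbut-2-en-1-yl)-4H-chromen-4-one | COc1cc2occ(-c3ccc(OCc4ccccc4)cc3)c(=O)c2c(O)c1CC=C(C)C
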